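## Retrosynthetic overview

1. Target ⇒ bridged spiro enol ether: the last operations are a zerovalent-palladium double prenylation at C5 and hydroxide opening of a temporary C7'–O–C2 bridge.
2. Bridged ether ⇒ 7'-methylidene spiro dienone, by tether-controlled intramolecular oxymercuration (sets C7').
3. Spiro dienone ⇒ 3-alkyl isovalerylphloroglucinol, by the key step: a dearomative palladium-catalysed allylic C–H alkylation (spiro C–C bond, ring B, spiro centre).
4. Alkyl phloroglucinol ⇒ reductive alkylation of fragment 1 (isovalerylphloroglucinol; ring A by Claisen cyclisation of a triketo ester) with fragment 2 (cyclopentane hydroxy aldehyde; ring C by aldol of a keto-aldehyde cut from a Diels–Alder cyclohexene).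
5. Ring order: A and C in parallel branches, then B by the spiro closure, then the temporary oxa bridge; the prenyl groups come last.

Assumption: the target is handled as the enol tautomer of the given SMILES, and the catalyst antipodes named in steps 4 and 10 are taken to give the stated configurations (the mirror-image catalyst is used otherwise).

Locants: ring A is the spiro cyclohexane C1–C6 (C1 spiro, C2 the carbonyl beside the acyl-bearing C3, C4 the enol carbon, C5 the carbon that receives the prenyl groups, C6 the other carbonyl). Rings B and C are the hydrindane C1'–C7a' (C5' = C1, C3' and C7' the carbinol carbons, C3a'/C7a' the ring fusion).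

## Route

Step 1
Reactants: 1 pentane-2,4-dione (acetylacetone); 2 methyl 3-methylbutanoate
Product: 3 triketone 8-methylnonane-2,4,6-trione
Conditions: LiN(iPr)2 (3 equiv), THF, −78 to 0 °C; then 1 M HCl
Reagents that add atoms: none
Why: Claisen acylation of the acetylacetone dianion, whose terminal carbanion is the more nucleophilic site and attacks the ester (Harris triketone synthesis); no stereocentre is formed.

Step 2
Reactants: 3 triketone 8-methylnonane-2,4,6-trione; 4 dimethyl carbonate
Product: 5 triketo ester methyl 9-methyl-3,5,7-trioxodecanoate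
Conditions: LiN(iPr)2 (4 equiv), THF, −78 to 0 °C; then 4, −78 °C to rt; 1 M HCl
Reagents that add atoms: none
Why: the third, kinetic deprotonation of the polyanion occurs at the terminal methyl rather than at the isobutyl methylene, and this carbanion is methoxycarbonylated by the carbonate (Claisen condensation).

Step 3
Reactants: 5 triketo ester methyl 9-methyl-3,5,7-trioxodecanoate
Product: 6 isovalerylphloroglucinol 3-methyl-1-(2,4,6-trihydroxyphenyl)butan-1-one
Conditions: Mg(OMe)2 (3 equiv), MeOH, reflux; then 1 M HCl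
Reagents that add atoms: none
Why: biomimetic Claisen (Dieckmann-type) cyclisation of the magnesium-chelated polyketide chain, in which C6 attacks the ester carbonyl while the enolised ketones are protected from the competing aldol closure, followed by aromatisation.

Step 4
Reactants: 7 2-methylbuta-1,3-diene (isoprene); 8 but-3-en-2-one
Product: 9 ketone 1-[(1R)-4-methylcyclohex-3-en-1-yl]ethan-1-one
Conditions: (S)-o-tolyl-CBS-oxazaborolidine (10 mol %), Tf2NH (8 mol %), CH2Cl2, −40 °C
Reagents that add atoms: none
Why: catalytic asymmetric Diels–Alder reaction in which the cationic oxazaborolidine activates the enone and shields one of its faces, giving the para adduct with the R centre that becomes C7a' of the target.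

Step 5
Reactants: 9 ketone 1-[(1R)-4-methylcyclohex-3-en-1-yl]ethan-1-one
Product: 10 (R)-limonene (4R)-1-methyl-4-(prop-1-en-2-yl)cyclohex-1-ene
Conditions: Ph3PCH3Br, KN(SiMe3)2, THF, −78 to 0 °C
Reagents that add atoms: methyltriphenylphosphonium bromide, C[P+](c1ccccc1)(c1ccccc1)c1ccccc1.[Br-]
Why: Wittig methylenation of the methyl ketone with the non-stabilised ylide at low temperature gives the isopropenyl group without epimerising the adjacent stereocentre.

Step 6
Reactants: 10 (R)-limonene (4R)-1-methyl-4-(prop-1-en-2-yl)cyclohex-1-ene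
Product: 11 keto-aldehyde (3R)-6-oxo-3-(prop-1-en-2-yl)heptanal
Conditions: O3 (1.0 equiv), CH2Cl2/MeOH, −78 °C; then Me2S, −78 °C to rt
Reagents that add atoms: ozone, [O-][O+]=O
Why: chemoselective ozonolysis, the electron-richer trisubstituted ring alkene reacting with one equivalent of ozone much faster than the 1,1-disubstituted isopropenyl group.

Step 7
Reactants: 11 keto-aldehyde (3R)-6-oxo-3-(prop-1-en-2-yl)heptanal
Product: 12 hydroxy aldehyde (1S,2R,5R)-2-hydroxy-2-methyl-5-(prop-1-en-2-yl)cyclopentane-1-carbaldehyde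
Conditions: L-proline (20 mol %), CH2Cl2, 0 °C to rt
Reagents that add atoms: none
Why: enamine catalysis makes the aldehyde the donor in a reversible 5-enolexo intramolecular aldol addition to the methyl ketone, and under this thermodynamic control the existing centre places the formyl group trans to the isopropenyl group and cis to the new hydrogen-bonded hydroxyl (methyl trans), which sets C3a' and C3'.

Step 8
Reactants: 13 3-methylbut-2-en-1-ol (prenol); 14 methyl chloroformate
Product: 15 carbonate methyl 3-methylbut-2-en-1-yl carbonate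
Conditions: pyridine, CH2Cl2, 0 °C to rt
Reagents that add atoms: none
Why: O-acylation of the allylic alcohol gives the carbonate that later serves as a neutral π-allyl precursor releasing its own methoxide base.

Step 9
Reactants: 6 isovalerylphloroglucinol 3-methyl-1-(2,4,6-trihydroxyphenyl)butan-1-one; 12 hydroxy aldehyde (1S,2R,5R)-2-hydroxy-2-methyl-5-(prop-1-en-2-yl)cyclopentane-1-carbaldehyde
Product: 17 alkylated phloroglucinol 1-[2,4,6-trihydroxy-3-{[(1S,2R,5R)-2-hydroxy-2-methyl-5-(prop-1-en-2-yl)cyclopentyl]methyl}phenyl]-3-methylbutan-1-one, via quinone methide 16 (not isolated)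
Conditions: L-proline (20 mol %), Hantzsch ester (1.2 equiv), CH2Cl2/EtOH, rt (6 in twofold excess)
Reagents that add atoms: none
Why: three-component reductive alkylation (Knoevenagel-type condensation to the ortho-quinone methide, then transfer hydrogenation by the Hantzsch ester) gives mono-C-alkylation at one of the two equivalent ring positions without O-alkylation and creates no new stereocentre.

Step 10
Reactants: 17 alkylated phloroglucinol 1-[2,4,6-trihydroxy-3-{[(1S,2R,5R)-2-hydroxy-2-methyl-5-(prop-1-en-2-yl)cyclopentyl]methyl}phenyl]-3-methylbutan-1-one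
Product: 18 spiro dienone (1S,3'R,3a'S,7a'R)-3',4,6-trihydroxy-3'-methyl-7'-methylidene-3-(3-methylbutanoyl)-1',2',3',3a',4',6',7',7a'-octahydrospiro[cyclohexa-3,5-diene-1,5'-inden]-2-one
Conditions: Pd(OAc)2 (10 mol %), (S,S)-aryl sulfoxide–oxazoline ligand (ArSOX type, 12 mol %), 2,5-dimethyl-1,4-benzoquinone (1.5 equiv), 1,4-dioxane (0.01 M), 45 °C
Reagents that add atoms: none
Why: Proposed new method: intramolecular dearomative allylic C–H alkylation under divalent-palladium/sulfoxide catalysis — acetate-assisted cleavage of a methyl C–H bond of the 1,1-disubstituted isopropenyl group gives a 2-substituted π-allylpalladium, the alkyl-bearing (ipso) carbon of the tethered phloroglucinol attacks a CH2 terminus through a six-membered transition state to form the spiro C–C bond and ring B, the quinone reoxidises zerovalent palladium, and the chiral ligand rather than the remote ring-C centres selects the arene face so that the acyl-flanked carbonyl C2 becomes axial (1S); the closest known reactions are White-type Pd(OAc)2/sulfoxide allylic C–H alkylations of terminal olefins (including the ArSOX variant that creates quaternary centres on the nucleophile) and zerovalent-palladium dearomative allylic alkylations of phenols and acylphloroglucinols with allylic carbonates, neither shown for a 1,1-disubstituted olefin closing a spiro ring on a phloroglucinol carbon.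

Step 11
Reactants: 18 spiro dienone (1S,3'R,3a'S,7a'R)-3',4,6-trihydroxy-3'-methyl-7'-methylidene-3-(3-methylbutanoyl)-1',2',3',3a',4',6',7',7a'-octahydrospiro[cyclohexa-3,5-diene-1,5'-inden]-2-one
Product: 20 bridged enol ether (1R,3'R,3a'S,7'S,7a'R)-2,7'-epoxy-3',4-dihydroxy-3',7'-dimethyl-3-(3-methylbutanoyl)-1',2',3',3a',4',6',7',7a'-octahydrospiro[cyclohexa-2,4-diene-1,5'-inden]-6-one, via alkylmercury trifluoroacetate 19 (not isolated)
Conditions: Hg(OCOCF3)2 (2.2 equiv), THF, 0 °C; then NaBH4, 3 M NaOH, 0 °C; dilute HCl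
Reagents that add atoms: none
Why: intramolecular oxymercuration–demercuration in which Markovnikov capture of the mercurinium ion is possible only for the oxygen on the axial C2 (1,3-diaxial to C7'), so the new C7'–O bond is axial and the methyl group equatorial (7'S) with no free cation that could scramble C7a'.

Step 12
Reactants: 20 bridged enol ether (1R,3'R,3a'S,7'S,7a'R)-2,7'-epoxy-3',4-dihydroxy-3',7'-dimethyl-3-(3-methylbutanoyl)-1',2',3',3a',4',6',7',7a'-octahydrospiro[cyclohexa-2,4-diene-1,5'-inden]-6-one; 15 carbonate methyl 3-methylbut-2-en-1-yl carbonate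
Product: 22 target CNP0198642.2 (1S,3'R,3a'S,7'S,7a'R)-3',4,7'-trihydroxy-3',7'-dimethyl-3-(3-methylbutanoyl)-5,5-bis(3-methylbut-2-en-1-yl)-1',2',3',3a',4',6',7',7a'-octahydrospiro[cyclohex-3-ene-1,5'-indene]-2,6-dione, via diprenyl enol ether 21 (not isolated)
Conditions: 15 (2.5 equiv), Pd(PPh3)4 (5 mol %), THF, 45 °C; then 1 M LiOH, THF/H2O, 45 °C; 1 M HCl to pH 3
Reagents that add atoms: lithium hydroxide, [Li+].[OH-]
Why: Tsuji–Trost allylic alkylation with zerovalent palladium prenylates the only enolisable ring carbon (C5) twice at the less hindered π-allyl terminus (O-allyl isomers re-ionise to the C-products), after which hydroxide adds to the doubly activated β-alkoxy enone carbon C2 and expels the tertiary alkoxide (addition–elimination), leaving the C7'–O bond and its configuration untouched.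

## Compound list

1 | pentane-2,4-dione (acetylacetone) | CC(=O)CC(C)=O | starting material
2 | methyl 3-methylbutanoate (methyl isovalerate) | COC(=O)CC(C)C | starting material
3 | 8-methylnonane-2,4,6-trione | CC(=O)CC(=O)CC(=O)CC(C)C | intermediate
4 | dimethyl carbonate | COC(=O)OC | starting material
5 | methyl 9-methyl-3,5,7-trioxodecanoate | COC(=O)CC(=O)CC(=O)CC(=O)CC(C)C | intermediate
6 | 3-methyl-1-(2,4,6-trihydroxyphenyl)butan-1-one (isovalerylphloroglucinol, fragment 1) | CC(C)CC(=O)c1c(O)cc(O)cc1O | intermediate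
7 | 2-methylbuta-1,3-diene (isoprene) | CC(=C)C=C | starting material
8 | but-3-en-2-one (methyl vinyl ketone) | CC(=O)C=C | starting material
9 | 1-[(1R)-4-methylcyclohex-3-en-1-yl]ethan-1-one | CC1=CC[C@@H](CC1)C(C)=O | intermediate
10 | (4R)-1-methyl-4-(prop-1-en-2-yl)cyclohex-1-ene ((R)-limonene) | CC1=CC[C@@H](CC1)C(C)=C | intermediate
11 | (3R)-6-oxo-3-(prop-1-en-2-yl)heptanal | O=CC[C@@H](CCC(C)=O)C(C)=C | intermediate
12 | (1S,2R,5R)-2-hydroxy-2-methyl-5-(prop-1-en-2-yl)cyclopentane-1-carbaldehyde (fragment 2; CHO cis to OH, trans to isopropenyl) | O=C[C@H]1[C@@H](CC[C@@]1(C)O)C(C)=C | intermediate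
13 | 3-methylbut-2-en-1-ol (prenol) | CC(C)=CCO | starting material
14 | methyl chloroformate | COC(=O)Cl | starting material
15 | methyl 3-methylbut-2-en-1-yl carbonate | COC(=O)OCC=C(C)C | intermediate
16 | ortho-quinone methide: 3,5-dihydroxy-6-{[(1S,2R,5R)-2-hydroxy-2-methyl-5-(prop-1-en-2-yl)cyclopentyl]methylidene}-2-(3-methylbutanoyl)cyclohexa-2,4-dien-1-one (alkylidene geometry not defined) | CC(C)CC(=O)C1=C(O)C=C(O)C(=C[C@H]2[C@@H](CC[C@@]2(C)O)C(C)=C)C1=O | intermediate
17 | 1-[2,4,6-trihydroxy-3-{[(1S,2R,5R)-2-hydroxy-2-methyl-5-(prop-1-en-2-yl)cyclopentyl]methyl}phenyl]-3-methylbutan-1-one | CC(C)CC(=O)c1c(O)cc(O)c(C[C@H]2[C@@H](CC[C@@]2(C)O)C(C)=C)c1O | intermediate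
18 | (1S,3'R,3a'S,7a'R)-3',4,6-trihydroxy-3'-methyl-7'-methylidene-3-(3-methylbutanoyl)-1',2',3',3a',4',6',7',7a'-octahydrospiro[cyclohexa-3,5-diene-1,5'-inden]-2-one (trans-fused hydrindane; C2 carbonyl axial on ring B) | CC(C)CC(=O)C1=C(O)C=C(O)[C@@]2(C[C@H]3[C@@H](CC[C@@]3(C)O)C(=C)C2)C1=O | intermediate
19 | organomercurial: compound 20 with CH2HgOCOCF3 in place of the 7'-methyl group (7'S, C–O axial) | O=C1C=C(O)C(C(=O)CC(C)C)=C4[C@]12C[C@H]3[C@@H](CC[C@@]3(C)O)[C@@](C[Hg]OC(=O)C(F)(F)F)(O4)C2 | intermediate
20 | (1R,3'R,3a'S,7'S,7a'R)-2,7'-epoxy-3',4-dihydroxy-3',7'-dimethyl-3-(3-methylbutanoyl)-1',2',3',3a',4',6',7',7a'-octahydrospiro[cyclohexa-2,4-diene-1,5'-inden]-6-one (oxygen bridge from C7' to C2; spiro centre spatially as in 18, label changes because the C2/C6 priorities swap) | O=C1C=C(O)C(C(=O)CC(C)C)=C4[C@]12C[C@H]3[C@@H](CC[C@@]3(C)O)[C@@](C)(O4)C2 | intermediate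
21 | (1R,3'R,3a'S,7'S,7a'R)-2,7'-epoxy-3'-hydroxy-3',7'-dimethyl-3-(3-methylbutanoyl)-5,5-bis(3-methylbut-2-en-1-yl)-1',2',3',3a',4',6',7',7a'-octahydrospiro[cyclohex-2-ene-1,5'-indene]-4,6-dione | O=C1C(CC=C(C)C)(CC=C(C)C)C(=O)C(C(=O)CC(C)C)=C4[C@]12C[C@H]3[C@@H](CC[C@@]3(C)O)[C@@](C)(O4)C2 | intermediate
22 | CNP0198642.2: (1S,3'R,3a'S,7'S,7a'R)-3',4,7'-trihydroxy-3',7'-dimethyl-3-(3-methylbutanoyl)-5,5-bis(3-methylbut-2-en-1-yl)-1',2',3',3a',4',6',7',7a'-octahydrospiro[cyclohex-3-ene-1,5'-indene]-2,6-dione | CC(C)=CCC1(CC=C(C)C)C(=O)[C@@]2(C[C@H]3[C@@H](CC[C@@]3(C)O)[C@@](C)(O)C2)C(=O)C(C(=O)CC(C)C)=C1O | target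

## Step count and risks

Total step count: 12. Longest linear sequence: 8 steps (4, 5, 6, 7, 9, 10, 11, 12); the other branches are steps 1–3 and step 8.

Steps most likely to fail:

Step 7 (aldol). The tertiary aldol can dehydrate to the conjugated enal under amine catalysis, or settle as a diastereomer mixture. The fallback sets out from 11 and comes back at 12. Compound 11 is deliberately cyclised and dehydrated with piperidine/AcOH (benzene, reflux) to the enal (5S)-2-methyl-5-(prop-1-en-2-yl)cyclopent-1-ene-1-carbaldehyde F1. Alkaline H2O2 (MeOH, 0 °C) epoxidises it anti to the isopropenyl group to the epoxy aldehyde (1S,2S,5R)-5-methyl-2-(prop-1-en-2-yl)-6-oxabicyclo[3.1.0]hexane-1-carbaldehyde F2. Reductive cleavage of its Cα–O bond with Na[PhSeB(OEt)3] (EtOH, AcOH, 0 °C) then gives 12; the carbinol centre is now fixed by the epoxidation face and the formyl-bearing centre by protonation that leaves the formyl trans to the isopropenyl group.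

Step 10 (the new C–H spirocyclisation). The electron-rich phloroglucinol may be oxidised by the quinone, the methine C–H may be cleaved instead of the methyl C–H, or the ligand may not control the spiro centre. The fallback uses known chemistry; it sets out from 10 and comes back at 18. Allylic metalation of 10 at the isopropenyl methyl (n-BuLi/TMEDA), then B(OMe)3 and H2O2/NaOH, gives the allylic alcohol 2-[(1R)-4-methylcyclohex-3-en-1-yl]prop-2-en-1-ol F3. Compound 14 with pyridine converts it into the carbonate methyl 2-[(1R)-4-methylcyclohex-3-en-1-yl]prop-2-en-1-yl carbonate F4. Ozonolysis as in step 6 gives the keto-aldehyde methyl (3R)-2-methylidene-6-oxo-3-(2-oxoethyl)heptyl carbonate F5. Aldol closure as in step 7 gives the hydroxy aldehyde methyl 2-[(1R,2S,3R)-2-formyl-3-hydroxy-3-methylcyclopentyl]prop-2-en-1-yl carbonate F6. Reductive alkylation of 6 as in step 9 passes through the carbonate-bearing quinone methide F7 and gives the carbonate-bearing alkylated phloroglucinol F8. A zerovalent-palladium intramolecular dearomative Tsuji–Trost alkylation (Pd2(dba)3, (R,R)-DACH-phenyl Trost ligand, CH2Cl2, rt) then closes ring B at the ipso carbon and returns to the route at 18; any epimer at the spiro centre is removed by chromatography.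

Step 12 (double prenylation and bridge opening). Hydroxide may attack the non-enolisable C4/C6 diketone (retro-Claisen) instead of C2, or the hindered bridge may resist opening. The fallback sets out from 18 and comes back at 22 without ever forming the bridge. Mukaiyama hydration of the exocyclic alkene (Co(acac)2, PhSiH3, O2, iPrOH, rt) gives the free tertiary alcohol, the des-prenyl spiro diol F9, with the C7' epimers separated by chromatography. The zerovalent-palladium double prenylation of step 12 (15, Pd(PPh3)4, THF, 45 °C, no hydroxide stage) then delivers 22 directly.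

## Further compounds

F1 | step 7 | (5S)-2-methyl-5-(prop-1-en-2-yl)cyclopent-1-ene-1-carbaldehyde | O=CC1=C(C)CC[C@H]1C(C)=C
F2 | step 7 | (1S,2S,5R)-5-methyl-2-(prop-1-en-2-yl)-6-oxabicyclo[3.1.0]hexane-1-carbaldehyde | O=C[C@@]12O[C@]1(C)CC[C@H]2C(C)=C
F3 | step 10 | 2-[(1R)-4-methylcyclohex-3-en-1-yl]prop-2-en-1-ol | CC1=CC[C@@H](CC1)C(=C)CO
F4 | step 10 | methyl 2-[(1R)-4-methylcyclohex-3-en-1-yl]prop-2-en-1-yl carbonate | CC1=CC[C@@H](CC1)C(=C)COC(=O)OC
F5 | step 10 | methyl (3R)-2-methylidene-6-oxo-3-(2-oxoethyl)heptyl carbonate | O=CC[C@@H](CCC(C)=O)C(=C)COC(=O)OC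
F6 | step 10 | methyl 2-[(1R,2S,3R)-2-formyl-3-hydroxy-3-methylcyclopentyl]prop-2-en-1-yl carbonate | O=C[C@H]1[C@@H](CC[C@@]1(C)O)C(=C)COC(=O)OC
F7 | step 10 | carbonate-bearing quinone methide (analogue of 16 from 6 and F6) | CC(C)CC(=O)C1=C(O)C=C(O)C(=C[C@H]2[C@@H](CC[C@@]2(C)O)C(=C)COC(=O)OC)C1=O
F8 | step 10 | carbonate-bearing alkylated phloroglucinol (analogue of 17 with CH2OCO2Me on the alkene carbon) | CC(C)CC(=O)c1c(O)cc(O)c(C[C@H]2[C@@H](CC[C@@]2(C)O)C(=C)COC(=O)OC)c1O
F9 | step 12 | des-prenyl spiro diol (1S,3'R,3a'S,7'S,7a'R)-3',4,6,7'-tetrahydroxy-3',7'-dimethyl-3-(3-methylbutanoyl)-1',2',3',3a',4',6',7',7a'-octahydrospiro[cyclohexa-3,5-diene-1,5'-inden]-2-one | CC(C)CC(=O)C1=C(O)C=C(O)[C@@]2(C[C@H]3[C@@H](CC[C@@]3(C)O)[C@@](C)(O)C2)C1=O
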